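**Retrosynthetic overview**
- Target 18 comes from the triphenolic enone 13 in the last step through a traceless C–N bond. The ketone becomes a sulfonylhydrazone (C=N), asymmetric reduction makes a C–N stereocentre, and loss of N2 from the allylic diazene relays it to the (1S) C–H centre while moving the alkene to the 2,3-position.
- 13 comes from its trimethyl ether 12 (BBr3, before any acid-sensitive alkene exists). 12 comes from aryl bromide 10 and 3,5-dimethoxystyrene 11 by a Heck reaction that sets the E-alkene.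
- 10 comes from vinylogous ester 6 and the benzylic Grignard reagent of 7 (Stork–Danheiser addition and transposition forms the ArCH2–C bond).
- 6 comes from 2-methylcyclohexane-1,3-dione 1 by vinylogous ester formation and double methylation.
- No ring is formed: the cyclohexene ring comes from 1 and the two benzene rings from 7 and 11.

Assumption: benzylic chloride 7 (5-bromo-2-methoxybenzyl chloride), styrene 11 and both antipodes of the ruthenium catalyst are bought as catalogue items.

**Step 1**
Reactants: 1 2-methylcyclohexane-1,3-dione; 2 2-methylpropan-1-ol (isobutanol)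
Product: 3 2-methyl-3-(2-methylpropoxy)cyclohex-2-en-1-one
Conditions: i-BuOH (3 equiv), TsOH·H2O (2 mol %), toluene, reflux, Dean–Stark
Reagents that add atoms: 2-methylpropan-1-ol (2), CC(C)CO
Why: Acid-catalysed vinylogous esterification of a symmetric cyclic 1,3-diketone, driven by azeotropic removal of water; no regiochemical or stereochemical question arises.

**Step 2**
Reactants: 3 2-methyl-3-(2-methylpropoxy)cyclohex-2-en-1-one; 4 iodomethane
Product: 6 2,6,6-trimethyl-3-(2-methylpropoxy)cyclohex-2-en-1-one, via monomethyl enone 5 (not isolated)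
Conditions: LiN(i-Pr)2 (1.1 equiv), THF, −78 °C, then MeI, −78 → 0 °C; recool to −78 °C, LiN(i-Pr)2 (1.2 equiv), then MeI, → rt (one pot)
Reagents that add atoms: iodomethane (4), CI
Why: Kinetic deprotonation of a vinylogous ester occurs at the alpha-prime carbon (C6), so two successive enolate C-methylations (Stork–Danheiser alkylation) build the gem-dimethyl group and leave no stereocentre.

**Step 3**
Reactants: 6 2,6,6-trimethyl-3-(2-methylpropoxy)cyclohex-2-en-1-one; 7 4-bromo-2-(chloromethyl)-1-methoxybenzene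
Product: 10 3-[(5-bromo-2-methoxyphenyl)methyl]-2,4,4-trimethylcyclohex-2-en-1-one, via benzylic Grignard reagent 8 (not isolated), via tertiary allylic alcohol 9 (not isolated)
Conditions: 7, Mg turnings, Et2O, 0 °C; then 6, LaCl3·2LiCl (0.3 equiv), THF, 0 °C → rt; then 1 M HCl, THF, rt
Reagents that add atoms: 4-bromo-2-(chloromethyl)-1-methoxybenzene (7), COc1ccc(Br)cc1CCl; water, O
Why: Magnesium inserts into the benzylic C–Cl bond much faster than into the aryl C–Br bond at 0 °C, the benzyl Grignard reagent adds 1,2 to the carbonyl (which has no alpha-hydrogen on the gem-dimethyl side), and aqueous acid hydrolyses the enol ether with allylic transposition (Stork–Danheiser enone synthesis), placing ArCH2 on the beta-carbon next to CMe2.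

**Step 4**
Reactants: 10 3-[(5-bromo-2-methoxyphenyl)methyl]-2,4,4-trimethylcyclohex-2-en-1-one; 11 1-ethenyl-3,5-dimethoxybenzene (3,5-dimethoxystyrene)
Product: 12 3-({5-[(E)-2-(3,5-dimethoxyphenyl)ethenyl]-2-methoxyphenyl}methyl)-2,4,4-trimethylcyclohex-2-en-1-one
Conditions: Pd(OAc)2 (3 mol %), [HP(t-Bu)3]BF4 (6 mol %), Cy2NMe, 1,4-dioxane, 90 °C
Reagents that add atoms: 3,5-dimethoxystyrene (11), C=Cc1cc(OC)cc(OC)c1
Why: Mizoroki–Heck reaction in which the bulky electron-rich phosphine lets zerovalent palladium add to the electron-rich aryl bromide, and syn-insertion followed by syn-beta-hydride elimination gives the E-stilbene; the tetrasubstituted enone alkene does not insert.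

**Step 5**
Reactants: 12 3-({5-[(E)-2-(3,5-dimethoxyphenyl)ethenyl]-2-methoxyphenyl}methyl)-2,4,4-trimethylcyclohex-2-en-1-one
Product: 13 3-({5-[(E)-2-(3,5-dihydroxyphenyl)ethenyl]-2-hydroxyphenyl}methyl)-2,4,4-trimethylcyclohex-2-en-1-one
Conditions: BBr3 (6 equiv), CH2Cl2, −78 °C → rt; then MeOH, aq. NaHCO3
Reagents that add atoms: none
Why: Lewis-acid cleavage of aryl methyl ethers by BBr3 (aryloxydibromoborane plus MeBr, then hydrolysis), done here because the conjugated tetrasubstituted enone and the stilbene tolerate it, whereas the trisubstituted alkene of the target next to a free ortho-phenol would not.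

**Step 6**
Reactants: 13 3-({5-[(E)-2-(3,5-dihydroxyphenyl)ethenyl]-2-hydroxyphenyl}methyl)-2,4,4-trimethylcyclohex-2-en-1-one; 14 4-methylbenzenesulfonohydrazide
Product: 18 5-[(E)-2-(4-hydroxy-3-{[(1S)-2,6,6-trimethylcyclohex-2-en-1-yl]methyl}phenyl)ethenyl]benzene-1,3-diol, via tosylhydrazone 15 (not isolated), via allylic hydrazine 16 (not isolated), via allylic diazene 17 (not isolated)
Conditions: TsNHNH2 (1.05 equiv), AcOH (cat.), MeCN, 50 °C; then RuCl(TsDPEN)(p-cymene) (2 mol %, the enantiomer that gives (S)-16 being chosen by trial), HCO2H/Et3N (5:2), 25 °C; then Et3N, 60 °C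
Reagents that add atoms: none
Why: Proposed new method: an enantioselective reductive 1,3-transposition of an enone, in which condensation forms the C=N bond of 15, the chiral Ru–H (Noyori–Ikariya asymmetric transfer hydrogenation, with the alkenyl flank of the C=N playing the part of the aryl group of an aryl ketimine) delivers hydride to the Re face of the hydrazone carbon to give the (S)-configured C–N stereocentre of 16, base-induced loss of p-toluenesulfinate gives diazene 17, and its concerted suprafacial retro-ene loss of N2 puts the N–H hydrogen on the fully substituted beta-carbon from the face that carried nitrogen, so the C–N stereocentre becomes the (1S) C–H stereocentre and the alkene is left out of conjugation; the closest known reactions are the racemic hydride reduction of enone tosylhydrazones with alkene transposition, the Mitsunobu-based allylic diazene transposition of chiral allylic alcohols, and asymmetric transfer hydrogenation of imines, whereas asymmetric reduction of an alpha,beta-unsaturated N-sulfonylhydrazone coupled to this relay has not been shown.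

**Compound list**
1 | 2-methylcyclohexane-1,3-dione | CC1C(=O)CCCC1=O | starting material
2 | 2-methylpropan-1-ol (isobutanol) | CC(C)CO | starting material
3 | 2-methyl-3-(2-methylpropoxy)cyclohex-2-en-1-one | CC1=C(OCC(C)C)CCCC1=O | intermediate
4 | iodomethane | CI | starting material
5 | 2,6-dimethyl-3-(2-methylpropoxy)cyclohex-2-en-1-one (racemic, not isolated) | CC1=C(OCC(C)C)CCC(C)C1=O | intermediate
6 | 2,6,6-trimethyl-3-(2-methylpropoxy)cyclohex-2-en-1-one | CC1=C(OCC(C)C)CCC(C)(C)C1=O | intermediate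
7 | 4-bromo-2-(chloromethyl)-1-methoxybenzene | COc1ccc(Br)cc1CCl | starting material
8 | (5-bromo-2-methoxybenzyl)magnesium chloride (not isolated) | COc1ccc(Br)cc1C[Mg]Cl | intermediate
9 | 1-[(5-bromo-2-methoxyphenyl)methyl]-2,6,6-trimethyl-3-(2-methylpropoxy)cyclohex-2-en-1-ol (racemic, not isolated) | CC1=C(OCC(C)C)CCC(C)(C)C1(O)Cc1cc(Br)ccc1OC | intermediate
10 | 3-[(5-bromo-2-methoxyphenyl)methyl]-2,4,4-trimethylcyclohex-2-en-1-one | CC1=C(Cc2cc(Br)ccc2OC)C(C)(C)CCC1=O | intermediate
11 | 1-ethenyl-3,5-dimethoxybenzene (3,5-dimethoxystyrene) | C=Cc1cc(OC)cc(OC)c1 | starting material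
12 | 3-({5-[(E)-2-(3,5-dimethoxyphenyl)ethenyl]-2-methoxyphenyl}methyl)-2,4,4-trimethylcyclohex-2-en-1-one | CC1=C(Cc2cc(/C=C/c3cc(OC)cc(OC)c3)ccc2OC)C(C)(C)CCC1=O | intermediate
13 | 3-({5-[(E)-2-(3,5-dihydroxyphenyl)ethenyl]-2-hydroxyphenyl}methyl)-2,4,4-trimethylcyclohex-2-en-1-one | CC1=C(Cc2cc(/C=C/c3cc(O)cc(O)c3)ccc2O)C(C)(C)CCC1=O | intermediate
14 | 4-methylbenzenesulfonohydrazide | Cc1ccc(cc1)S(=O)(=O)NN | starting material
15 | N-tosylhydrazone of 13 at the ring carbonyl, E at C=N (NHTs anti to the ring-methyl carbon; not isolated) | CC1=C(Cc2cc(/C=C/c3cc(O)cc(O)c3)ccc2O)C(C)(C)CC/C1=N\NS(=O)(=O)c1ccc(C)cc1 | intermediate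
16 | N'-[(1S)-3-({5-[(E)-2-(3,5-dihydroxyphenyl)ethenyl]-2-hydroxyphenyl}methyl)-2,4,4-trimethylcyclohex-2-en-1-yl]-4-methylbenzenesulfonohydrazide (not isolated) | CC1=C(Cc2cc(/C=C/c3cc(O)cc(O)c3)ccc2O)C(C)(C)CC[C@@H]1NNS(=O)(=O)c1ccc(C)cc1 | intermediate
17 | 5-[(E)-2-(3-{[(3S)-3-diazenyl-2,6,6-trimethylcyclohex-1-en-1-yl]methyl}-4-hydroxyphenyl)ethenyl]benzene-1,3-diol (N=N geometry not fixed, not isolated) | CC1=C(Cc2cc(/C=C/c3cc(O)cc(O)c3)ccc2O)C(C)(C)CC[C@@H]1N=N | intermediate
18 | 5-[(E)-2-(4-hydroxy-3-{[(1S)-2,6,6-trimethylcyclohex-2-en-1-yl]methyl}phenyl)ethenyl]benzene-1,3-diol | CC1=CCCC(C)(C)[C@@H]1Cc1cc(/C=C/c2cc(O)cc(O)c2)ccc1O | target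

**Step count**
Total steps: 6. Longest linear sequence: 6 (1 → 3 → 6 → 10 → 12 → 13 → 18).

**Three steps most likely to fail**

Step 6 (the proposed step). Hydride transfer from the ruthenium hydride to a weakly basic sulfonylhydrazone may be slow or poorly face-selective. The sense of induction must be checked by chiral HPLC on the first run. The fallback uses known chemistry, sets out from 13 and comes back at 18. Silylation of 13 (TBSCl, imidazole, DMF) gives the tris(tert-butyldimethylsilyl) ether of the enone F1. Corey–Bakshi–Shibata reduction ((S)-2-methyl-CBS-oxazaborolidine, catecholborane, toluene, −78 °C) gives the (1R)-allylic alcohol F2. Mitsunobu displacement with 2-nitrobenzenesulfonohydrazide (PPh3, DEAD, N-methylmorpholine, −30 °C) forms, with inversion, the (1S)-N-allyl-N-sulfonylhydrazine F3. On warming to 23 °C this loses 2-nitrobenzenesulfinic acid to give the allylic diazene F4, whose retro-ene loss of N2 gives the tris(silyl) ether of the target F5. Cleavage with n-Bu4NF/AcOH in THF at 0 °C gives 18.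

Step 3. The Grignard reagent must form at the benzylic chloride without touching the aryl bromide or undergoing Wurtz coupling, and must then add to a hindered carbonyl. The fallback sets out from 6 and comes back at 10, and introduces bromine only after the C–C bond is made. Commercial 2-methoxybenzylmagnesium chloride in THF adds to 6 to give the tertiary allylic alcohol F6. This is hydrolysed in the same flask (1 M HCl) to the bromine-free enone 3-[(2-methoxyphenyl)methyl]-2,4,4-trimethylcyclohex-2-en-1-one F7. NBS in MeCN at 0 °C then brominates the anisole ring para to the methoxy group to give 10; the conjugated tetrasubstituted alkene is inert to these conditions.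

Step 5. Triple demethylation with BBr3 in the presence of the electron-rich stilbene may give oligomers or incomplete cleavage. The fallback sets out from 10 and comes back at 13, and replaces the two resorcinol methyl ethers by base-labile acetates. BBr3 (CH2Cl2, −78 → 0 °C) on the simple mono-ether 10 gives the bromophenol 3-[(5-bromo-2-hydroxyphenyl)methyl]-2,4,4-trimethylcyclohex-2-en-1-one F8. Heck coupling with purchased 3,5-diacetoxystyrene (Pd(OAc)2, P(o-tol)3, Et3N, MeCN, 85 °C) gives the stilbene diacetate F9; any acetyl migration to the free phenol is harmless. Methanolysis (K2CO3, MeOH, rt) gives 13.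

**Further compounds**
F1 | step 6 | 3-({5-[(E)-2-{3,5-bis[(tert-butyldimethylsilyl)oxy]phenyl}ethenyl]-2-[(tert-butyldimethylsilyl)oxy]phenyl}methyl)-2,4,4-trimethylcyclohex-2-en-1-one | CC1=C(Cc2cc(/C=C/c3cc(O[Si](C)(C)C(C)(C)C)cc(O[Si](C)(C)C(C)(C)C)c3)ccc2O[Si](C)(C)C(C)(C)C)C(C)(C)CCC1=O
F2 | step 6 | (1R)-3-({5-[(E)-2-{3,5-bis[(tert-butyldimethylsilyl)oxy]phenyl}ethenyl]-2-[(tert-butyldimethylsilyl)oxy]phenyl}methyl)-2,4,4-trimethylcyclohex-2-en-1-ol | CC1=C(Cc2cc(/C=C/c3cc(O[Si](C)(C)C(C)(C)C)cc(O[Si](C)(C)C(C)(C)C)c3)ccc2O[Si](C)(C)C(C)(C)C)C(C)(C)CC[C@H]1O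
F3 | step 6 | N-[(1S)-3-({5-[(E)-2-{3,5-bis[(tert-butyldimethylsilyl)oxy]phenyl}ethenyl]-2-[(tert-butyldimethylsilyl)oxy]phenyl}methyl)-2,4,4-trimethylcyclohex-2-en-1-yl]-2-nitrobenzenesulfonohydrazide | CC1=C(Cc2cc(/C=C/c3cc(O[Si](C)(C)C(C)(C)C)cc(O[Si](C)(C)C(C)(C)C)c3)ccc2O[Si](C)(C)C(C)(C)C)C(C)(C)CC[C@@H]1N(N)S(=O)(=O)c1ccccc1[N+](=O)[O-]
F4 | step 6 | (3S)-3-diazenyl-2,6,6-trimethylcyclohex-1-ene carrying the tris(silyl)-protected stilbenylmethyl group at C1 (allylic diazene, not isolated) | CC1=C(Cc2cc(/C=C/c3cc(O[Si](C)(C)C(C)(C)C)cc(O[Si](C)(C)C(C)(C)C)c3)ccc2O[Si](C)(C)C(C)(C)C)C(C)(C)CC[C@@H]1N=N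
F5 | step 6 | tris(tert-butyldimethylsilyl) ether of 18, (1S) | CC1=CCCC(C)(C)[C@@H]1Cc1cc(/C=C/c2cc(O[Si](C)(C)C(C)(C)C)cc(O[Si](C)(C)C(C)(C)C)c2)ccc1O[Si](C)(C)C(C)(C)C
F6 | step 3 | 1-[(2-methoxyphenyl)methyl]-2,6,6-trimethyl-3-(2-methylpropoxy)cyclohex-2-en-1-ol (racemic, not isolated) | CC1=C(OCC(C)C)CCC(C)(C)C1(O)Cc1ccccc1OC
F7 | step 3 | 3-[(2-methoxyphenyl)methyl]-2,4,4-trimethylcyclohex-2-en-1-one | CC1=C(Cc2ccccc2OC)C(C)(C)CCC1=O
F8 | step 5 | 3-[(5-bromo-2-hydroxyphenyl)methyl]-2,4,4-trimethylcyclohex-2-en-1-one | CC1=C(Cc2cc(Br)ccc2O)C(C)(C)CCC1=O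
F9 | step 5 | 5-[(E)-2-{4-hydroxy-3-[(2,6,6-trimethyl-3-oxocyclohex-1-en-1-yl)methyl]phenyl}ethenyl]-1,3-phenylene diacetate | CC1=C(Cc2cc(/C=C/c3cc(OC(C)=O)cc(OC(C)=O)c3)ccc2O)C(C)(C)CCC1=O
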